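**Retrosynthetic overview**
- Target ⇒ penta-O-allyl precursor: the acid and the four phenols carry the same mask, removed at the end with zerovalent palladium under neutral conditions.
- Key disconnection: the benzylic C–O bond of the central ester, made by the new step, an electrophilic aroyloxylation of a laterally lithiated toluate (ring B) by a symmetrical diaroyl peroxide (ring A).
- The peroxide is assembled from two different partners, a peroxy acid and an acid chloride. Both, and the ester partner, come from one bis-allyl-protected acid, made by Pinnick oxidation of the bis-allyl ether of 2,4-dihydroxy-3,6-dimethylbenzaldehyde.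
- Ring formation: none. Ring A (acyl half) and ring B (benzyl half) are carried intact from the same aldehyde; the order is protect, oxidise, branch (ester / acid chloride / peroxy acid), join to the peroxide, couple, deprotect.

Assumption: the target has no stereocentre (it is achiral), so no stereocontrol is needed; 2,4-dihydroxy-3,6-dimethylbenzaldehyde is taken as a catalogue compound.

**Route**

Step 1
Reactants: 1 2,4-dihydroxy-3,6-dimethylbenzaldehyde
Product: 2 2,4-bis(allyloxy)-3,6-dimethylbenzaldehyde
Conditions: allyl bromide (3 equiv), K2CO3 (3 equiv), KI (cat.), DMF, 65 °C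
Reagents that add atoms: allyl bromide C=CCBr
Why: Williamson ether synthesis (SN2 of both phenoxides on allyl bromide); warm DMF and iodide overcome the hydrogen-bonded, flanked 2-OH, and no stereocentre is created.

Step 2
Reactants: 2 2,4-bis(allyloxy)-3,6-dimethylbenzaldehyde
Product: 3 2,4-bis(allyloxy)-3,6-dimethylbenzoic acid
Conditions: NaClO2 (3 equiv), NaH2PO4 (3 equiv), 2-methyl-2-butene (15 equiv), t-BuOH/THF/H2O, 0 → 25 °C
Reagents that add atoms: sodium chlorite [Na+].[O-]Cl=O
Why: Pinnick (Lindgren) oxidation, in which chlorous acid adds to the hindered aldehyde and fragments to the acid while 2-methyl-2-butene consumes the HOCl, so the allyl ethers and the electron-rich ring are not chlorinated.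

Step 3
Reactants: 3 2,4-bis(allyloxy)-3,6-dimethylbenzoic acid
Product: 4 allyl 2,4-bis(allyloxy)-3,6-dimethylbenzoate
Conditions: allyl bromide (1.3 equiv), K2CO3 (1.5 equiv), DMF, 25 °C
Reagents that add atoms: allyl bromide C=CCBr
Why: Carboxylate O-alkylation (SN2 on allyl bromide), which works for a 2,6-disubstituted benzoic acid because the bond is made at the allyl carbon and not at the hindered carbonyl.

Step 4
Reactants: 3 2,4-bis(allyloxy)-3,6-dimethylbenzoic acid
Product: 5 2,4-bis(allyloxy)-3,6-dimethylbenzoyl chloride
Conditions: (COCl)2 (1.5 equiv), DMF (cat.), CH2Cl2, 0 → 25 °C, evaporate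
Reagents that add atoms: oxalyl chloride O=C(Cl)C(Cl)=O
Why: Acid chloride formation through the Vilsmeier-type chloroiminium salt; the allyl ethers and the arene are inert and the volatile by-products leave on evaporation.

Step 5
Reactants: 5 2,4-bis(allyloxy)-3,6-dimethylbenzoyl chloride
Product: 6 2,4-bis(allyloxy)-3,6-dimethylperoxybenzoic acid
Conditions: 50% aq. H2O2 (8 equiv), NaOH (2.1 equiv), MgSO4·7H2O (cat.), THF/H2O, −5 → 0 °C, 20 min; cold aq. NaH2PO4 to pH 5; extract into toluene at 0 °C, dry, titrate, use at once
Reagents that add atoms: hydrogen peroxide OO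
Why: Perhydrolysis of an acid chloride (acyl substitution by the small alpha-effect nucleophile HOO−, the standard preparation of aromatic peroxy acids); the large excess of H2O2 suppresses double acylation, and the peroxy acid is held first as its non-electrophilic sodium salt and then cold and dilute, so the slow epoxidation of the deactivated terminal allyl ether alkenes does not compete.

Step 6
Reactants: 6 2,4-bis(allyloxy)-3,6-dimethylperoxybenzoic acid; 5 2,4-bis(allyloxy)-3,6-dimethylbenzoyl chloride
Product: 7 bis[2,4-bis(allyloxy)-3,6-dimethylbenzoyl] peroxide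
Conditions: 6 (1.0 equiv) in toluene, aq. Na2CO3 (1.1 equiv), Bu4NHSO4 (cat.), 0 °C; add 5 (1.05 equiv) in toluene, 0 °C, dark, 1 h; cold wash, dry, solution kept at or below 0 °C and titrated
Reagents that add atoms: none
Why: Schotten–Baumann acylation of a peroxycarboxylate anion by an acid chloride under phase transfer, the standard way to a diacyl peroxide of defined composition; the ortho substituents slow hydrolysis of 5 more than attack by the alpha-effect peroxy anion, and because both partners derive from acid 3 the peroxide is symmetrical.

Step 7
Reactants: 4 allyl 2,4-bis(allyloxy)-3,6-dimethylbenzoate; 7 bis[2,4-bis(allyloxy)-3,6-dimethylbenzoyl] peroxide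
Product: 9 allyl 2,4-bis(allyloxy)-6-{[2,4-bis(allyloxy)-3,6-dimethylbenzoyl]oxymethyl}-3-methylbenzoate, via benzylic lithium species 8 (not isolated)
Conditions: LiN(iPr)2 (1.05 equiv), THF, −78 °C, 30 min; cannulate into 7 (1.2 equiv), THF, −78 → −40 °C; 1 M HCl
Reagents that add atoms: lithium diisopropylamide [Li]N(C(C)C)C(C)C (supplies only the lithium of 8; every atom of 9 comes from 4 and 7)
Why: Proposed new method: an umpolung esterification by electrophilic aroyloxylation of a laterally lithiated toluate, in which LiN(iPr)2 removes a proton only from the 6-methyl group (ortho to the ester, giving the ester-stabilised benzylic anion 8; the 3-methyl group is not acidified) and this soft carbanion attacks the weak O–O bond of 7 in an SN2 reaction at oxygen that expels the carboxylate of 3, while the two ortho substituents on each aroyl group shield the peroxide carbonyls from acyl attack and either oxygen of the symmetrical peroxide gives the same product, so the hindered acid is delivered as an aroyloxy cation equivalent and the benzylic C–O bond is made without a lactonisation-prone benzylic halide (an electron-transfer/radical-pair pathway would collapse to the same ester, and inverse addition into excess peroxide keeps the more acidic product away from unreacted anion); the closest known reaction type is the benzoyloxylation of enolates, enamines and Grignard reagents with dibenzoyl peroxide; no stereocentre is formed.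

Step 8
Reactants: 9 allyl 2,4-bis(allyloxy)-6-{[2,4-bis(allyloxy)-3,6-dimethylbenzoyl]oxymethyl}-3-methylbenzoate
Product: 10 6-{[(2,4-dihydroxy-3,6-dimethylbenzoyl)oxy]methyl}-2,4-dihydroxy-3-methylbenzoic acid
Conditions: Pd(PPh3)4 (10 mol %), morpholine (15 equiv), THF, 25 °C; cold 1 M HCl work-up
Reagents that add atoms: none
Why: Tsuji–Trost-type deallylation, in which zerovalent palladium ionises the allyl ester and the four aryl allyl ethers to pi-allyl complexes that morpholine intercepts, under neutral conditions that leave the hindered benzylic ester intact; the product has no stereocentre.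

**Compound list**
1 | 2,4-dihydroxy-3,6-dimethylbenzaldehyde | Cc1cc(O)c(C)c(O)c1C=O | starting material
2 | 2,4-bis(allyloxy)-3,6-dimethylbenzaldehyde | Cc1cc(OCC=C)c(C)c(OCC=C)c1C=O | intermediate
3 | 2,4-bis(allyloxy)-3,6-dimethylbenzoic acid | Cc1cc(OCC=C)c(C)c(OCC=C)c1C(=O)O | intermediate
4 | allyl 2,4-bis(allyloxy)-3,6-dimethylbenzoate | Cc1cc(OCC=C)c(C)c(OCC=C)c1C(=O)OCC=C | intermediate
5 | 2,4-bis(allyloxy)-3,6-dimethylbenzoyl chloride | Cc1cc(OCC=C)c(C)c(OCC=C)c1C(Cl)=O | intermediate
6 | 2,4-bis(allyloxy)-3,6-dimethylperoxybenzoic acid | Cc1cc(OCC=C)c(C)c(OCC=C)c1C(=O)OO | intermediate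
7 | bis[2,4-bis(allyloxy)-3,6-dimethylbenzoyl] peroxide | Cc1cc(OCC=C)c(C)c(OCC=C)c1C(=O)OOC(=O)c1c(C)cc(OCC=C)c(C)c1OCC=C | intermediate
8 | allyl 2,4-bis(allyloxy)-6-(lithiomethyl)-3-methylbenzoate (benzylic lithium species drawn in its C-lithio form) | [Li]Cc1cc(OCC=C)c(C)c(OCC=C)c1C(=O)OCC=C | intermediate
9 | allyl 2,4-bis(allyloxy)-6-{[2,4-bis(allyloxy)-3,6-dimethylbenzoyl]oxymethyl}-3-methylbenzoate | Cc1cc(OCC=C)c(C)c(OCC=C)c1C(=O)OCc1cc(OCC=C)c(C)c(OCC=C)c1C(=O)OCC=C | intermediate
10 | 6-{[(2,4-dihydroxy-3,6-dimethylbenzoyl)oxy]methyl}-2,4-dihydroxy-3-methylbenzoic acid (CNP0110620.0; achiral) | Cc1cc(O)c(C)c(O)c1C(=O)OCc1cc(O)c(C)c(O)c1C(=O)O | target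

**Step count and risks**
Total step count: 8. Longest linear sequence: 7 (steps 1, 2, 4, 5, 6, 7, 8).

The three steps most likely to fail:

Step 7 (the proposed new step). Electron transfer from 8 to 7 may let radicals escape, giving the bibenzyl dimer and induced peroxide decomposition in THF, and the acid so formed would quench 8. The fallback uses known chemistry and sets out from 4. It is lithiated exactly as in the route to 8, and the anion is quenched at −78 °C with C2Cl6 to give the benzylic chloride allyl 2,4-bis(allyloxy)-6-(chloromethyl)-3-methylbenzoate F1. F1 is then alkylated by the caesium salt of acid 3 (Cs2CO3, NaI cat., DMF, 25 °C, an SN2 carboxylate alkylation run cold so that the ortho-ester does not lactonise). This comes back to the route at 9.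

Step 5. The free peroxy acid 6 may epoxidise its own allyl groups or decompose during the acidification and extraction, and the hindered chloride 5 may be perhydrolysed only sluggishly. The fallback sets out from 3, which is activated with 1,1'-carbonyldiimidazole in THF to the acyl imidazole 1-[2,4-bis(allyloxy)-3,6-dimethylbenzoyl]imidazole F2. F2 is treated with the urea adduct of H2O2 (0.5 equiv, two molecules of F2 per molecule of H2O2) at −20 °C under anhydrous, homogeneous conditions. The peroxy acid formed first is acylated at once by a second molecule of F2 and never accumulates, so the peroxide is obtained in solution, titrated and used directly. This comes back to the route at 7.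

Step 8. The flanked 2-O-allyl groups may come off slowly, and the freed resorcinol rings may be C-allylated by the pi-allyl complex. The fallback sets out from 9. [Ir(cod)(PMePh2)2]PF6 (activated with H2, THF, 25 °C) isomerises all five O-allyl groups to O-(E)-prop-1-enyl groups, giving (E)-prop-1-enyl 2,4-bis[(E)-prop-1-enyloxy]-6-({2,4-bis[(E)-prop-1-enyloxy]-3,6-dimethylbenzoyl}oxymethyl)-3-methylbenzoate F3. Its enol ethers and enol ester are then hydrolysed with 1 M HCl in acetone/H2O at 40 °C, with no palladium allyl species present. This comes back to the route at 10.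

**Further compounds**
F1 | step 7 | allyl 2,4-bis(allyloxy)-6-(chloromethyl)-3-methylbenzoate | ClCc1cc(OCC=C)c(C)c(OCC=C)c1C(=O)OCC=C
F2 | step 5 | 1-[2,4-bis(allyloxy)-3,6-dimethylbenzoyl]imidazole | Cc1cc(OCC=C)c(C)c(OCC=C)c1C(=O)n1ccnc1
F3 | step 8 | (E)-prop-1-enyl 2,4-bis[(E)-prop-1-enyloxy]-6-({2,4-bis[(E)-prop-1-enyloxy]-3,6-dimethylbenzoyl}oxymethyl)-3-methylbenzoate | Cc1cc(O/C=C/C)c(C)c(O/C=C/C)c1C(=O)OCc1cc(O/C=C/C)c(C)c(O/C=C/C)c1C(=O)O/C=C/C
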